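In the early minutes of this flask the catalyst works and dies at once, so I follow the rate of making target and what wears it down.

starting material 2.9 M; free catalyst 13 mM; impurity 3.0 mM

    catalyst intermediate → free catalyst + target (k1 = 0.32 /s)
    free catalyst → spent catalyst B (k2 = 0.0045 /s)
    free catalyst + impurity → spent catalyst A (k3 = 28 /M/s)
    starting material + free catalyst ⇌ catalyst intermediate (K4 = 0.41 /M, k4 = 0.24 /M/s)

1. the form that holds most of the catalyst when 10% of the starting material are converted (spent catalyst A / spent catalyst B / catalyst intermediate / free catalyst)
2. its share of the catalyst then

I take the intermediate as made and used at equal rates, so with the starting material at 95.0% of its charge, halfway to 10% conversion, intermediate stands to free catalyst as 0.730, and 42.2% of the working catalyst is intermediate. With all the catalyst working, target would form at 0.0363 /min of the charge. The impurity slows this first: its rate per free catalyst, with impurity as charged, is 5.0 /min, far above the 0.27 /min of the step to spent catalyst B, so I book a quick loss of 23.1% of the catalyst, a factor 0.769 on the rate.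

The slower wear comes from the step to spent catalyst B. Release of target outruns it by 51.9, and this is what I carry: target made per catalyst lost to that step, the turnover budget, a turnover number. By my reckoning, reaching 10% conversion therefore costs 43.0% of the catalyst as spent catalyst B, more than the impurity's share or the 34.0% still live. The rate then stands at a factor 0.442 of its value after the impurity, and as it fades the target should end near 17.9% of the charge.

The forecast says spent catalyst B at 43%, from “the ratio of turnover to first-order death”, about 50 turnovers.

The flask gives spent catalyst B at 42.8%. The impurity reaction ran early, for at 2.00 min impurity stands at 0% and spent catalyst A at 23.1%; the catalytic round and the step to spent catalyst B, both under way by then, ran on side by side, and at 20.0 min target stands at 16.5%, with 1.86% free catalyst and 1.19% intermediate. With twice the free catalyst, counting the same impurity, the same budget and an exponential fade of live catalyst give a factor 0.340 on the time to 10% conversion, and the simulated run gives 0.337.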